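## Retrosynthetic overview

1. Ring C (eleven-membered) is closed last by an intramolecular Nozaki–Hiyama–Kishi reaction forming C1–C2 (2-triflyloxy-alkene + aldehyde); C2 is then fixed by oxidation and oxazaborolidine reduction.
2. The C2–C7 chain is joined at C7–C8 by an intermolecular Nozaki–Hiyama–Kishi coupling of a ring A enol triflate with aldehyde 21; C7 is fixed the same way, and C5 comes from an ene-reductase reduction of an (E)-enal.
3. The 15,16-trans-diol comes from epoxidation and anti hydrolysis of a ring A diene; H11 comes from convex-face hydrogenation of a ring B enamide.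
4. Ring B is closed onto ring A by an organocatalytic desymmetrising Michael addition of a tethered β-keto ester to an achiral 4,4-disubstituted cyclohexadienone (first stereocentres, C10 and C14).
5. Ring order: A (dearomatised p-cresol) → B (Michael) → C (macrocyclisation).

Assumption: the SMILES is read as 2R,5S,7S,10S,11R,14S,15R,16R in the numbering below.

Numbering (not IUPAC, used for every compound): ring C = C1(=CH2)–C2(OAc)–C3–C4–C5(Me)–C6–C7(OAc)–C8=C9(Me)–C10–C11; ring A = C8, C9, C10, C14, C15, C16; ring B = C10, C11, C12, C13, C14; C14 carries the angular methyl. β is the face of the 14-methyl: H10, H11, 14-Me and 15-OH are β; 16-OH and the C11–C1 bond are α.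

## Route

Step 1
Reactants: 1 4-methylphenol; 2 allyltrimethylsilane
Product: 3 4-allyl-4-methylcyclohexa-2,5-dien-1-one
Conditions: PhI(OAc)2 (1.2 equiv), 2 (5 equiv), (CF3)2CHOH, −15 °C
Reagents that add atoms: none
Why: Oxidative dearomatisation with Hosomi–Sakurai-type trapping: the phenoxenium ion is captured at the para carbon by the allylsilane, giving an achiral dienone that already holds the future C14 quaternary carbon.

Step 2
Reactants: 3 4-allyl-4-methylcyclohexa-2,5-dien-1-one
Product: 4 2-(1-methyl-4-oxocyclohexa-2,5-dien-1-yl)acetaldehyde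
Conditions: O3 (1.0 equiv), CH2Cl2/MeOH, −78 °C; then PPh3, −78 °C → rt
Reagents that add atoms: ozone, [O-][O+]=O
Why: Ozonolysis; the electron-rich terminal alkene is cleaved much faster than the two electron-poor dienone alkenes.

Step 3
Reactants: 4 2-(1-methyl-4-oxocyclohexa-2,5-dien-1-yl)acetaldehyde; 5 ethyl diazoacetate
Product: 6 ethyl 4-(1-methyl-4-oxocyclohexa-2,5-dien-1-yl)-3-oxobutanoate
Conditions: SnCl2 (10 mol %), CH2Cl2, rt
Reagents that add atoms: none
Why: Roskamp homologation: Lewis-acid-promoted addition of the diazo ester to the aldehyde and 1,2-hydride shift with loss of N2 give the β-keto ester without base, so the dienone is untouched.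

Step 4
Reactants: 6 ethyl 4-(1-methyl-4-oxocyclohexa-2,5-dien-1-yl)-3-oxobutanoate
Product: 7 cis-fused bicyclic keto ester (ring A: 8-ketone, C15=C16; ring B: 12-ketone, 11-CO2Et; H10 and 14-Me both β; C11 epimers/enol)
Conditions: 9-epi-aminoquinine- or 9-epi-aminoquinidine-derived N-[3,5-bis(trifluoromethyl)phenyl]squaramide (10 mol %), toluene, 0 °C
Reagents that add atoms: none
Why: Desymmetrising intramolecular Michael addition (5-exo-trig) under bifunctional hydrogen-bond/Brønsted-base catalysis: the catalyst-bound β-keto ester attacks one of the two enantiotopic enone β-carbons, setting C10 and C14 (cis fusion is enforced by the tether), with the quinine- or quinidine-derived pseudo-enantiomer chosen to give the enantiomer drawn.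

Step 5
Reactants: 7 cis-fused bicyclic keto ester
Product: 8 enol triflate (C11=C12, 12-OTf, 11-CO2Et; ring A unchanged)
Conditions: NaH (1.05 equiv), THF, 0 °C; PhNTf2, 0 °C → rt
Reagents that add atoms: N-phenylbis(trifluoromethanesulfonimide), O=S(=O)(N(c1ccccc1)S(=O)(=O)C(F)(F)F)C(F)(F)F
Why: O-sulfonylation of the β-keto ester enolate, the only site deprotonated by one equivalent of base; it also removes the acidic C11–H so that retro-Michael opening is no longer possible.

Step 6
Reactants: 8 enol triflate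
Product: 9 enone–enoate (ring B: C11=C12 with 11-CO2Et; ring A: 8-ketone, C15=C16)
Conditions: Pd(OAc)2 (5 mol %), PPh3 (10 mol %), HCO2H, n-Bu3N, DMF, 60 °C
Reagents that add atoms: none
Why: Palladium-catalysed formate reduction of the enol triflate (oxidative addition, formate–hydride transfer, reductive elimination) removes the C12 oxygen and leaves the cyclopentene carboxylate.

Step 7
Reactants: 9 enone–enoate
Product: 10 9-methyl enone–enoate (9β-Me epimer drawn; both C9 epimers converge in step 8)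
Conditions: LiN(i-Pr)2 (1.05 equiv), THF, −78 °C; MeI, DMPU, −78 → −30 °C
Reagents that add atoms: iodomethane, CI
Why: Kinetic α′-enolate alkylation of the cyclohexenone; C9 is the only enolisable ketone α-position (C14 is quaternary) and ketone deprotonation outpaces γ-deprotonation of the enoate.

Step 8
Reactants: 10 9-methyl enone–enoate
Product: 11 dienyl triflate (C8(OTf)=C9(Me), C15=C16; ring B enoate)
Conditions: KN(SiMe3)2 (1.1 equiv), THF, −78 °C; PhNTf2, −78 → 0 °C
Reagents that add atoms: N-phenylbis(trifluoromethanesulfonimide), O=S(=O)(N(c1ccccc1)S(=O)(=O)C(F)(F)F)C(F)(F)F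
Why: Cross-conjugated dienolate formation by removal of the single remaining α′-hydrogen and O-triflation give the tetrasubstituted C8=C9(Me) alkene regiospecifically.

Step 9
Reactants: 11 dienyl triflate
Product: 12 15β,16β-epoxide of 11
Conditions: m-CPBA (1.1 equiv), NaHCO3, CH2Cl2, 0 °C
Reagents that add atoms: 3-chloroperbenzoic acid, O=C(OO)c1cccc(Cl)c1
Why: Prilezhaev epoxidation; only C15=C16 is electron-rich enough (the enol triflate and enoate alkenes are deactivated), and the peracid approaches the convex β-face of the cis-fused bicycle, away from ring B.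

Step 10
Reactants: 12 15β,16β-epoxide
Product: 13 15β,16α-diol (C8 enol triflate, ring B enoate)
Conditions: HClO4 (10 mol %), THF/H2O (3:1), 0 °C → rt
Reagents that add atoms: water, O
Why: Acid-catalysed anti epoxide opening by water at the allylic C16 (C15 is neopentyl) inverts C16 and gives the 15β,16α trans-diol.

Step 11
Reactants: 13 15β,16α-diol
Product: 14 15β,16α-bis(tert-butyldimethylsilyl) ether
Conditions: TBSOTf (3 equiv), 2,6-lutidine, CH2Cl2, −78 → 0 °C
Reagents that add atoms: tert-butyldimethylsilyl trifluoromethanesulfonate, CC(C)(C)[Si](C)(C)OS(=O)(=O)C(F)(F)F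
Why: Silyl triflate protection also reaches the hindered neopentyl 15-OH; the two TBS ethers last to the final step and come off without harming acetates.

Step 12
Reactants: 14 bis-TBS ether ester
Product: 15 N-methoxy-N-methyl amide of 14 (C11=C12 retained)
Conditions: MeNH(OMe)·HCl (3 equiv), i-PrMgCl (5.8 equiv), THF, −20 → 0 °C
Reagents that add atoms: N,O-dimethylhydroxylamine hydrochloride, CNOC.Cl
Why: Weinreb amidation by 1,2-addition of the chloromagnesium amide to the ester, done here while the planar conjugated ester is still unhindered.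

Step 13
Reactants: 16 pent-4-yn-1-ol
Product: 17 1-methoxy-4-[(pent-4-yn-1-yloxy)methyl]benzene
Conditions: NaH (1.05 equiv), 4-methoxybenzyl chloride, n-Bu4NI (cat.), THF/DMF, 0 °C → rt
Reagents that add atoms: 4-methoxybenzyl chloride, COc1ccc(CCl)cc1
Why: Williamson etherification of the alkoxide (the alkyne C–H is far less acidic); PMB is later removed oxidatively in the presence of silyl ethers.

Step 14
Reactants: 17 1-methoxy-4-[(pent-4-yn-1-yloxy)methyl]benzene
Product: 19 (E)-6-[(4-methoxybenzyl)oxy]-3-methylhex-2-en-1-ol, via (E)-alkenyldimethylalane 18 (not isolated)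
Conditions: Me3Al (2.5 equiv), Cp2ZrCl2 (0.25 equiv), CH2Cl2, 0 °C → rt; then n-BuLi, (CH2O)n, THF, −78 °C → rt
Reagents that add atoms: trimethylaluminium, C[Al](C)C; paraformaldehyde, C=O
Why: Negishi zirconium-catalysed carboalumination adds Me and Al syn across the alkyne, and the alkenyl alanate is hydroxymethylated with retention, fixing the (E)-trisubstituted alkene.

Step 15
Reactants: 19 (E)-6-[(4-methoxybenzyl)oxy]-3-methylhex-2-en-1-ol
Product: 20 (E)-6-[(4-methoxybenzyl)oxy]-3-methylhex-2-enal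
Conditions: MnO2 (15 equiv), CH2Cl2, rt
Reagents that add atoms: none
Why: Allylic alcohol oxidation on MnO2 under neutral conditions keeps the (E)-geometry.

Step 16
Reactants: 20 (E)-6-[(4-methoxybenzyl)oxy]-3-methylhex-2-enal
Product: 21 (S)-6-[(4-methoxybenzyl)oxy]-3-methylhexanal
Conditions: ene-reductase (flavin-dependent Old Yellow Enzyme family, (S)-selective NCR type, picked from a panel), NADH (2 mol %), formate dehydrogenase, HCO2Na, phosphate buffer pH 7.0, 5% i-PrOH, 30 °C
Reagents that add atoms: none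
Why: Ene-reductase bioreduction (anti addition of flavin hydride to C5 and a proton to C6) sets C5 as S from the geometrically pure (E)-enal, by analogy with geranial → (S)-citronellal.

Step 17
Reactants: 15 enol triflate Weinreb amide; 21 (S)-6-[(4-methoxybenzyl)oxy]-3-methylhexanal
Product: 22 C7 carbinol (C7–C8 bond formed; mixture of C7 epimers)
Conditions: CrCl2 (6 equiv), NiCl2 (2 mol %), DMF, rt; 21 (1.5 equiv)
Reagents that add atoms: none
Why: Nozaki–Hiyama–Kishi coupling: nickel inserts into the enol triflate, the alkenyl group passes to chromium and adds only to the aldehyde (amide, silyl ethers and PMB are tolerated); the C7 epimer mixture is corrected in steps 18–19.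

Step 18
Reactants: 22 C7 carbinol
Product: 23 C7 ketone (enone C7(=O)–C8=C9)
Conditions: Dess–Martin periodinane, NaHCO3, CH2Cl2, 0 °C → rt
Reagents that add atoms: none
Why: Dess–Martin oxidation under buffered, non-epimerising conditions converges both C7 epimers to one enone.

Step 19
Reactants: 23 C7 ketone
Product: 24 (7S)-alcohol
Conditions: (R)-2-methyl-CBS-oxazaborolidine (0.3 equiv), BH3·SMe2, toluene, −20 °C
Reagents that add atoms: none
Why: Corey–Bakshi–Shibata reduction: reagent-controlled hydride delivery with the alkenyl group as the large substituent gives the 7S carbinol; the unsaturated amide and hindered alkenes are inert at this temperature.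

Step 20
Reactants: 24 (7S)-alcohol
Product: 25 (7S)-triethylsilyl ether
Conditions: TESOTf, 2,6-lutidine, CH2Cl2, −78 °C
Reagents that add atoms: triethylsilyl trifluoromethanesulfonate, CC[Si](CC)(CC)OS(=O)(=O)C(F)(F)F
Why: Silyl triflate protection of the hindered allylic alcohol; TES survives the basic steps ahead and is later removed selectively beside TBS.

Step 21
Reactants: 25 (7S)-triethylsilyl ether
Product: 26 saturated ring B amide (H11 β, 11α-C(O)N(Me)OMe)
Conditions: H2 (1 atm), 5% Pd/C, pyridine (0.5 equiv), EtOAc, rt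
Reagents that add atoms: none
Why: Heterogeneous syn hydrogenation from the convex β-face (the α-face is shielded by ring A and the 16α-OTBS) puts H11 β and the acyl group α; pyridine-moderated Pd/C spares the PMB ether and the tetrasubstituted C8=C9.

Step 22
Reactants: 26 saturated ring B amide
Product: 27 11α-acetyl compound (methyl ketone, C1 = carbonyl carbon)
Conditions: MeMgBr (3 equiv), THF, −20 → 0 °C; aq. NH4Cl at 0 °C
Reagents that add atoms: methylmagnesium bromide, C[Mg]Br
Why: Weinreb ketone synthesis: the chelated tetrahedral intermediate prevents over-addition, and the cold quench avoids epimerising the α-acyl centre C11.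

Step 23
Reactants: 27 11α-acetyl compound
Product: 28 2-triflyloxy-alkene (C11–C1(OTf)=CH2)
Conditions: KN(SiMe3)2 (1.2 equiv), THF, −78 °C; PhNTf2, −78 °C
Reagents that add atoms: N-phenylbis(trifluoromethanesulfonimide), O=S(=O)(N(c1ccccc1)S(=O)(=O)C(F)(F)F)C(F)(F)F
Why: Kinetic deprotonation of the unhindered methyl group and O-triflation give the terminal enol triflate without touching the C11 stereocentre.

Step 24
Reactants: 28 2-triflyloxy-alkene
Product: 29 primary alcohol (C2–OH)
Conditions: DDQ (1.3 equiv), CH2Cl2/pH 7 phosphate buffer (10:1), 0 °C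
Reagents that add atoms: none
Why: Oxidative PMB cleavage (hydride abstraction, then hydrolysis of the oxocarbenium ion) leaves the TES and TBS ethers and the enol triflate intact.

Step 25
Reactants: 29 primary alcohol
Product: 30 C2 aldehyde
Conditions: Dess–Martin periodinane, NaHCO3, CH2Cl2, 0 °C
Reagents that add atoms: none
Why: Dess–Martin oxidation gives the aldehyde under neutral conditions.

Step 26
Reactants: 30 C2 aldehyde
Product: 31 ring C allylic alcohol (C1–C2 bond formed, exo-methylene at C1; C2 epimers)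
Conditions: CrCl2 (15 equiv), NiCl2 (0.2 equiv), DMSO/THF, 2 mM, slow addition, rt
Reagents that add atoms: none
Why: Intramolecular Nozaki–Hiyama–Kishi reaction at high dilution closes the eleven-membered ring from the unhindered terminal alkenyl triflate and delivers the 1,1-disubstituted alkene directly.

Step 27
Reactants: 31 ring C allylic alcohol
Product: 32 ring C α-methylene ketone (C2 ketone)
Conditions: Dess–Martin periodinane, NaHCO3, CH2Cl2, 0 °C
Reagents that add atoms: none
Why: Dess–Martin oxidation converges the C2 epimers under buffered conditions that do not move the exo-methylene into conjugation with ring B.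

Step 28
Reactants: 32 ring C α-methylene ketone
Product: 33 (2R)-alcohol
Conditions: (S)-2-methyl-CBS-oxazaborolidine (1.0 equiv), BH3·SMe2, toluene/CH2Cl2, −30 °C
Reagents that add atoms: none
Why: Corey–Bakshi–Shibata 1,2-reduction of the enone with the alkenyl group as the large substituent sets C2 as R under reagent control.

Step 29
Reactants: 33 (2R)-alcohol
Product: 34 (2R,7S)-diol, 15,16-bis-TBS ether
Conditions: HF·pyridine, pyridine, THF, 0 °C
Reagents that add atoms: none
Why: Buffered fluoride cleaves the secondary TES ether far faster than the TBS ethers and avoids acid ionisation of the allylic alcohols.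

Step 30
Reactants: 34 (2R,7S)-diol
Product: 35 2,7-diacetate, 15,16-bis-TBS ether
Conditions: Ac2O, DMAP, Et3N, CH2Cl2, rt
Reagents that add atoms: acetic anhydride, CC(=O)OC(C)=O
Why: DMAP-catalysed acylation of the two free allylic alcohols while O15 and O16 stay blocked.

Step 31
Reactants: 35 2,7-diacetate
Product: 36 CNP0286573.1 (2R,5S,7S,10S,11R,14S,15R,16R)
Conditions: HF·pyridine (excess), THF, 0 °C → rt
Reagents that add atoms: none
Why: Fluoride desilylation under non-basic conditions frees the 15,16-diol without acetate hydrolysis or 1,3-acyl migration from O7 to O16.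

## Compound list

1 | 4-methylphenol | Cc1ccc(O)cc1 | starting material
2 | allyltrimethylsilane | C=CC[Si](C)(C)C | starting material
3 | 4-allyl-4-methylcyclohexa-2,5-dien-1-one | C=CCC1(C)C=CC(=O)C=C1 | intermediate
4 | 2-(1-methyl-4-oxocyclohexa-2,5-dien-1-yl)acetaldehyde | O=CCC1(C)C=CC(=O)C=C1 | intermediate
5 | ethyl diazoacetate | CCOC(=O)C=[N+]=[N-] | starting material
6 | ethyl 4-(1-methyl-4-oxocyclohexa-2,5-dien-1-yl)-3-oxobutanoate | CCOC(=O)CC(=O)CC1(C)C=CC(=O)C=C1 | intermediate
7 | cis-fused bicyclic keto ester (8-ketone, C15=C16, 12-ketone, 11-CO2Et; H10 and 14-Me β; C11 unspecified) | O=C1C[C@@H]2C(C(=O)OCC)C(=O)C[C@]2(C)C=C1 | intermediate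
8 | enol triflate (C11=C12, 12-OTf, 11-CO2Et) | O=C1C[C@@H]2C(C(=O)OCC)=C(OS(=O)(=O)C(F)(F)F)C[C@]2(C)C=C1 | intermediate
9 | enone–enoate (C11=C12, 11-CO2Et; 8-ketone, C15=C16) | O=C1C[C@@H]2C(C(=O)OCC)=CC[C@]2(C)C=C1 | intermediate
10 | 9-methyl enone–enoate (9β-Me drawn) | O=C1[C@@H](C)[C@@H]2C(C(=O)OCC)=CC[C@]2(C)C=C1 | intermediate
11 | dienyl triflate (C8(OTf)=C9(Me), C15=C16, ring B enoate) | FC(F)(F)S(=O)(=O)OC1=C(C)[C@@H]2C(C(=O)OCC)=CC[C@]2(C)C=C1 | intermediate
12 | 15β,16β-epoxide | FC(F)(F)S(=O)(=O)OC1=C(C)[C@@H]2C(C(=O)OCC)=CC[C@]2(C)[C@H]3O[C@H]31 | intermediate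
13 | 15β,16α-diol | FC(F)(F)S(=O)(=O)OC1=C(C)[C@@H]2C(C(=O)OCC)=CC[C@]2(C)[C@@H](O)[C@@H]1O | intermediate
14 | 15β,16α-bis-TBS ether ethyl ester | FC(F)(F)S(=O)(=O)OC1=C(C)[C@@H]2C(C(=O)OCC)=CC[C@]2(C)[C@@H](O[Si](C)(C)C(C)(C)C)[C@@H]1O[Si](C)(C)C(C)(C)C | intermediate
15 | N-methoxy-N-methyl amide (ring A enol triflate, bis-TBS) | FC(F)(F)S(=O)(=O)OC1=C(C)[C@@H]2C(C(=O)N(C)OC)=CC[C@]2(C)[C@@H](O[Si](C)(C)C(C)(C)C)[C@@H]1O[Si](C)(C)C(C)(C)C | intermediate
16 | pent-4-yn-1-ol | C#CCCCO | starting material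
17 | 1-methoxy-4-[(pent-4-yn-1-yloxy)methyl]benzene | C#CCCCOCc1ccc(OC)cc1 | intermediate
18 | (E)-{5-[(4-methoxybenzyl)oxy]-2-methylpent-1-en-1-yl}dimethylalane | C[Al](C)/C=C(\C)CCCOCc1ccc(OC)cc1 | intermediate
19 | (E)-6-[(4-methoxybenzyl)oxy]-3-methylhex-2-en-1-ol | OC/C=C(\C)CCCOCc1ccc(OC)cc1 | intermediate
20 | (E)-6-[(4-methoxybenzyl)oxy]-3-methylhex-2-enal | O=C/C=C(\C)CCCOCc1ccc(OC)cc1 | intermediate
21 | (S)-6-[(4-methoxybenzyl)oxy]-3-methylhexanal | O=CC[C@@H](C)CCCOCc1ccc(OC)cc1 | intermediate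
22 | C7 carbinol (C7 epimers) | OC(C[C@@H](C)CCCOCc1ccc(OC)cc1)C1=C(C)[C@@H]2C(C(=O)N(C)OC)=CC[C@]2(C)[C@@H](O[Si](C)(C)C(C)(C)C)[C@@H]1O[Si](C)(C)C(C)(C)C | intermediate
23 | C7 ketone | O=C(C[C@@H](C)CCCOCc1ccc(OC)cc1)C1=C(C)[C@@H]2C(C(=O)N(C)OC)=CC[C@]2(C)[C@@H](O[Si](C)(C)C(C)(C)C)[C@@H]1O[Si](C)(C)C(C)(C)C | intermediate
24 | (7S)-alcohol | O[C@@H](C[C@@H](C)CCCOCc1ccc(OC)cc1)C1=C(C)[C@@H]2C(C(=O)N(C)OC)=CC[C@]2(C)[C@@H](O[Si](C)(C)C(C)(C)C)[C@@H]1O[Si](C)(C)C(C)(C)C | intermediate
25 | (7S)-triethylsilyl ether | CC[Si](CC)(CC)O[C@@H](C[C@@H](C)CCCOCc1ccc(OC)cc1)C1=C(C)[C@@H]2C(C(=O)N(C)OC)=CC[C@]2(C)[C@@H](O[Si](C)(C)C(C)(C)C)[C@@H]1O[Si](C)(C)C(C)(C)C | intermediate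
26 | saturated ring B amide (H11 β) | CC[Si](CC)(CC)O[C@@H](C[C@@H](C)CCCOCc1ccc(OC)cc1)C1=C(C)[C@@H]2[C@H](C(=O)N(C)OC)CC[C@]2(C)[C@@H](O[Si](C)(C)C(C)(C)C)[C@@H]1O[Si](C)(C)C(C)(C)C | intermediate
27 | 11α-acetyl compound | CC[Si](CC)(CC)O[C@@H](C[C@@H](C)CCCOCc1ccc(OC)cc1)C1=C(C)[C@@H]2[C@H](C(C)=O)CC[C@]2(C)[C@@H](O[Si](C)(C)C(C)(C)C)[C@@H]1O[Si](C)(C)C(C)(C)C | intermediate
28 | 2-triflyloxy-alkene (C1(OTf)=CH2), PMB ether | CC[Si](CC)(CC)O[C@@H](C[C@@H](C)CCCOCc1ccc(OC)cc1)C1=C(C)[C@@H]2[C@H](C(=C)OS(=O)(=O)C(F)(F)F)CC[C@]2(C)[C@@H](O[Si](C)(C)C(C)(C)C)[C@@H]1O[Si](C)(C)C(C)(C)C | intermediate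
29 | primary alcohol (C2–OH) | CC[Si](CC)(CC)O[C@@H](C[C@@H](C)CCCO)C1=C(C)[C@@H]2[C@H](C(=C)OS(=O)(=O)C(F)(F)F)CC[C@]2(C)[C@@H](O[Si](C)(C)C(C)(C)C)[C@@H]1O[Si](C)(C)C(C)(C)C | intermediate
30 | C2 aldehyde | CC[Si](CC)(CC)O[C@@H](C[C@@H](C)CCC=O)C1=C(C)[C@@H]2[C@H](C(=C)OS(=O)(=O)C(F)(F)F)CC[C@]2(C)[C@@H](O[Si](C)(C)C(C)(C)C)[C@@H]1O[Si](C)(C)C(C)(C)C | intermediate
31 | ring C allylic alcohol (C2 epimers) | C=C1C(O)CC[C@H](C)C[C@H](O[Si](CC)(CC)CC)C2=C(C)[C@@H]3[C@H]1CC[C@]3(C)[C@@H](O[Si](C)(C)C(C)(C)C)[C@@H]2O[Si](C)(C)C(C)(C)C | intermediate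
32 | ring C α-methylene ketone | C=C1C(=O)CC[C@H](C)C[C@H](O[Si](CC)(CC)CC)C2=C(C)[C@@H]3[C@H]1CC[C@]3(C)[C@@H](O[Si](C)(C)C(C)(C)C)[C@@H]2O[Si](C)(C)C(C)(C)C | intermediate
33 | (2R)-alcohol | C=C1[C@H](O)CC[C@H](C)C[C@H](O[Si](CC)(CC)CC)C2=C(C)[C@@H]3[C@H]1CC[C@]3(C)[C@@H](O[Si](C)(C)C(C)(C)C)[C@@H]2O[Si](C)(C)C(C)(C)C | intermediate
34 | (2R,7S)-diol, 15,16-bis-TBS ether | C=C1[C@H](O)CC[C@H](C)C[C@H](O)C2=C(C)[C@@H]3[C@H]1CC[C@]3(C)[C@@H](O[Si](C)(C)C(C)(C)C)[C@@H]2O[Si](C)(C)C(C)(C)C | intermediate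
35 | 2,7-diacetate, 15,16-bis-TBS ether | C=C1[C@H](OC(C)=O)CC[C@H](C)C[C@H](OC(C)=O)C2=C(C)[C@@H]3[C@H]1CC[C@]3(C)[C@@H](O[Si](C)(C)C(C)(C)C)[C@@H]2O[Si](C)(C)C(C)(C)C | intermediate
36 | CNP0286573.1 | C=C1[C@H](OC(C)=O)CC[C@H](C)C[C@H](OC(C)=O)C2=C(C)[C@@H]3[C@H]1CC[C@]3(C)[C@@H](O)[C@@H]2O | target

## Count and risks

Total: 31 steps. Longest linear sequence: 27 steps (steps 1–12, then 17–31); the side-chain branch is 4 steps (13–16).

The three steps most likely to fail:

Step 4 (desymmetrising Michael addition). The risks are the level of enantioselectivity and competing O-cyclisation. The fallback sets out from 3 and comes back at 10. Hydroboration–oxidation of the allyl group (dicyclohexylborane, THF, 0 °C; NaBO3) gives 4-(3-hydroxypropyl)-4-methylcyclohexa-2,5-dien-1-one F1. Dess–Martin oxidation gives 3-(1-methyl-4-oxocyclohexa-2,5-dien-1-yl)propanal F2. An intramolecular Stetter reaction (chiral aminoindanol-derived N-pentafluorophenyl triazolium salt, KN(SiMe3)2, toluene) then desymmetrises the dienone through the acyl-anion equivalent to the cis-fused 8,11-diketone F3. Selective dioxolane formation at the saturated C11 ketone gives the C11 ketal F4, α′-methylation (LiN(i-Pr)2, MeI) gives the 9-methyl ketal F5, and aqueous HCl gives the 9-methyl diketone F6. Kinetic enolisation toward the C12 methylene (KN(SiMe3)2, PhNTf2, −78 °C) gives the C11 enol triflate F7, and ethoxycarbonylation (Pd(OAc)2, 1,3-bis(diphenylphosphino)propane, CO, EtOH, Et3N) returns to 10.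

Step 9 (facial selectivity of the epoxidation). If the peracid attacks the α-face, step 10 would give the wrong trans-diol. The fallback sets out from 11 and comes back at 12. NBS in aqueous 1,2-dimethoxyethane forms the bromonium ion under the same α-facial bias, and water opens it at allylic C16 from the β-face to give the 15α-bromo-16β-hydroxy bromohydrin F8. NaH in THF then closes the ring by intramolecular SN2 displacement with inversion at C15, giving the β-epoxide 12.

Step 26 (closure of the eleven-membered ring). The risks are oligomerisation and transannular strain. The fallback sets out from 29 and comes back at 34. LiN(i-Pr)2 (3.5 equiv) eliminates triflic acid from the 2-triflyloxy-alkene to give the 11α-ethynyl alcohol F9, and Dess–Martin oxidation gives the ynal F10. Ni(cod)2 with the bulky carbene 1,3-bis(2,6-diisopropylphenyl)imidazol-2-ylidene and Et3SiH closes ring C by reductive alkyne–aldehyde coupling at the internal alkyne carbon, giving the exo-methylene macrocycle as its 2,7-bis(triethylsilyl) ether F11 (C2 epimers). HF·pyridine removes both triethylsilyl groups to give the 2,7-diol epimer mixture F12. MnO2 oxidises only the unhindered C2 allylic alcohol to the 7-hydroxy α-methylene ketone F13, and reduction with BH3·SMe2 and (S)-2-methyl-CBS-oxazaborolidine gives 34.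

## Further compounds

F1 | step 4 | 4-(3-hydroxypropyl)-4-methylcyclohexa-2,5-dien-1-one | OCCCC1(C)C=CC(=O)C=C1
F2 | step 4 | 3-(1-methyl-4-oxocyclohexa-2,5-dien-1-yl)propanal | O=CCCC1(C)C=CC(=O)C=C1
F3 | step 4 | cis-fused 8,11-diketone (C15=C16; H10 and 14-Me β) | O=C1C[C@@H]2C(=O)CC[C@]2(C)C=C1
F4 | step 4 | C11 ethylene ketal of the 8,11-diketone | O=C1C[C@@H]2C3(OCCO3)CC[C@]2(C)C=C1
F5 | step 4 | 9-methyl C11 ketal | O=C1[C@@H](C)[C@@H]2C3(OCCO3)CC[C@]2(C)C=C1
F6 | step 4 | 9-methyl 8,11-diketone | O=C1[C@@H](C)[C@@H]2C(=O)CC[C@]2(C)C=C1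
F7 | step 4 | C11 enol triflate (C11=C12), 9-methyl enone | O=C1[C@@H](C)[C@@H]2C(OS(=O)(=O)C(F)(F)F)=CC[C@]2(C)C=C1
F8 | step 9 | 15α-bromo-16β-hydroxy bromohydrin of 11 | FC(F)(F)S(=O)(=O)OC1=C(C)[C@@H]2C(C(=O)OCC)=CC[C@]2(C)[C@H](Br)[C@H]1O
F9 | step 26 | 11α-ethynyl alcohol | CC[Si](CC)(CC)O[C@@H](C[C@@H](C)CCCO)C1=C(C)[C@@H]2[C@H](C#C)CC[C@]2(C)[C@@H](O[Si](C)(C)C(C)(C)C)[C@@H]1O[Si](C)(C)C(C)(C)C
F10 | step 26 | ynal | CC[Si](CC)(CC)O[C@@H](C[C@@H](C)CCC=O)C1=C(C)[C@@H]2[C@H](C#C)CC[C@]2(C)[C@@H](O[Si](C)(C)C(C)(C)C)[C@@H]1O[Si](C)(C)C(C)(C)C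
F11 | step 26 | ring C 2,7-bis(triethylsilyl) ether (C2 epimers) | C=C1C(O[Si](CC)(CC)CC)CC[C@H](C)C[C@H](O[Si](CC)(CC)CC)C2=C(C)[C@@H]3[C@H]1CC[C@]3(C)[C@@H](O[Si](C)(C)C(C)(C)C)[C@@H]2O[Si](C)(C)C(C)(C)C
F12 | step 26 | 2,7-diol (C2 epimers), 15,16-bis-TBS ether | C=C1C(O)CC[C@H](C)C[C@H](O)C2=C(C)[C@@H]3[C@H]1CC[C@]3(C)[C@@H](O[Si](C)(C)C(C)(C)C)[C@@H]2O[Si](C)(C)C(C)(C)C
F13 | step 26 | 7-hydroxy α-methylene ketone | C=C1C(=O)CC[C@H](C)C[C@H](O)C2=C(C)[C@@H]3[C@H]1CC[C@]3(C)[C@@H](O[Si](C)(C)C(C)(C)C)[C@@H]2O[Si](C)(C)C(C)(C)C
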